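Early on, the red run looks like plain chemistry. In its first 8.00 h X falls to 27.4%, which, read as second order with Z at its charge, gives a rate constant of 0.176 M⁻¹ h⁻¹.

the same everywhere: X 0.20 M
- green: Z 1.1 equiv; run made earlier
- red: Z 4.6 equiv; run made earlier
- autumn: Z 0.800 equiv; time 2.5 d
- summer: Z 1.60 equiv; time 2.5 d
- spring: Z 3.20 equiv; time 2.5 d

- green (time / h: X / %, Q / %): 8.00: 75.3, 24.5; 15.0: 66.3, 33.6; 25.0: 59.7, 39.8; 30.0: 56.8, 41.8; 40.0: 54.4, 45.0
- red (time / h: X / %, Q / %): 8.00: 27.4, 70.4; 15.0: 12.1, 81.1; 25.0: 4.5, 83.9; 30.0: 3.1, 85.1; 40.0: 1.6, 83.6

(standard deviation of a reading: 0.3 percentage points)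

* part of the X that has reacted at the end, autumn
* part of the X that has reacted at the end, summer
* part of the X that has reacted at the end, spring
* what raising the equivalents of Z from its lowest to its highest value here does to the part of the X that has reacted (changes below 5 percentage points count as none) (it rises / no change / it falls)

Two chemists read these runs differently. The first holds that Z is a plain reagent, spent once per X. Autumn then has Z as its limiting reagent, and second-order kinetics with that constant gives 57.9% of the X reacted by 2.5 d, and 99.3% in spring.

The second looks at the end of the green run. Between 30.0 h and 40.0 h the green X falls by 0.00432 h⁻¹ of itself. Dividing that rate by the constant removes time and leaves a free c(Z) of about 0.0245 M. So the Z no longer free, per X reacted in green, which she calls the Z price, reads 2.14. That is near 2, and the listed steps offer a way: each X yields a G, which can take a second Z into L.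

At that price, while every G stays paired, the reacted part of X stays under the ceiling, the equivalents of Z over 2: 40.0% in autumn, 80.0% in summer. In spring it comes to 160%, more than the X charged, so it stands idle there.

The forecast sided with her, “free Z is being removed”, and gave 39% (34% to 44%) for autumn, 66% (59% to 73%) for summer, 94% (89% to 98%) for spring, and for the trend: it rises.

The simulation gives 37.2%, 68.1% and 96.5%; the trend is it rises, by 59 percentage points.

    X + Z → G + Q (k = 0.00420 M⁻¹ min⁻¹)
    Z + G ⇌ L, settled at all times (K = 57000 M⁻¹)
    Z ⇌ E (K = 0.460, k = 6.20 × 10⁻⁴ min⁻¹)
    Z + Q → J (k = 2.20 × 10⁻⁴ M⁻¹ min⁻¹)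

Autumn stands under its ceiling of 40.0%, far from the 57.9% of the first view. That view's region is spring, where its 99.3% lies 2.8 points from the flask, closer than in autumn. Autumn, summer and spring have not come to rest at 2.5 d. Left ten times as long, until 25.0 d, spring has reacted 100% of its X, but its Q has dropped from 84.8% to 40.8% while J has reached 59.2%. Left ten times as long, summer creeps to 79.4%, under its 80.0%. Its neighbour with 0.50 M of X, same ceiling, already shows 75.7% at 2.5 d. Left ten times as long, autumn reaches 41.7%, just past 40.0%, with 0.0975% of its Z free and c(G) unpaired at 0.00843 M.

The data come from a simulation on assumed constants; the scatter is artificial.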